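**Retrosynthetic overview**

- The strategy rests on the dihydrofuran ring: the O1–C2 bond and the C3–carbonyl bond sit on neighbouring carbons and are trans, the pattern left by anti addition of the benzo-ring oxygen (ortho to the alkene) and a carbonyl carbon across the C2=C3 bond of an E-2-hydroxystilbene.
- End-game disconnections: the five O-benzyl groups, then both aryl–C(=O) bonds (at C3 and at the end of the C5 chain), made together from a bis-Weinreb amide and one aryllithium used twice; this leads back to a diester.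
- Key disconnection: O1–C2 and C3–CO2Me of that diester, cut together in an asymmetric oxypalladation–methoxycarbonylation of the hydroxystilbene with CO and MeOH, which sets C2 and C3.
- The stilbene is reached by Heck coupling of an ortho-iodophenol ester with 4-benzyloxystyrene.
- Ring order: the dihydrofuran ring is the only ring formed (step 4); all benzene rings are bought.

Key step: step 4

Assumption (chemistry): the sense of induction of the chiral ligand in step 4 cannot be fixed on paper; a pilot run is to establish which enantiomer leads to the (2S,3S) series.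

**Step 1**
Reactants: 1 methyl 3-(4-hydroxyphenyl)propanoate
Product: 2 methyl 3-(4-hydroxy-3-iodophenyl)propanoate
Conditions: NIS (1.05 equiv), TsOH·H2O (cat.), MeCN, 0 °C to rt
Reagents that add atoms: N-iodosuccinimide, O=C1CCC(=O)N1I
Why: Electrophilic aromatic iodination should go ortho to the hydroxyl because the para position is blocked, and one equivalent of reagent should hold it at the mono-iodide.

**Step 2**
Reactants: 3 4-(benzyloxy)benzaldehyde
Product: 4 1-(benzyloxy)-4-ethenylbenzene
Conditions: Ph3PCH3Br, KOtBu, THF, 0 °C to rt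
Reagents that add atoms: methyltriphenylphosphonium bromide, C[P+](c1ccccc1)(c1ccccc1)c1ccccc1.[Br-]
Why: Wittig methylenation of an aromatic aldehyde with the non-stabilised ylide is dependable and leaves the benzyl ether alone.

**Step 3**
Reactants: 2 methyl 3-(4-hydroxy-3-iodophenyl)propanoate; 4 1-(benzyloxy)-4-ethenylbenzene
Product: 5 methyl 3-{3-[(E)-2-[4-(benzyloxy)phenyl]ethenyl]-4-hydroxyphenyl}propanoate
Conditions: Pd(OAc)2 (5 mol %), P(o-tol)3 (10 mol %), Et3N, DMF, 90 °C
Reagents that add atoms: none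
Why: Mizoroki–Heck reaction, in which oxidative addition of the aryl iodide, syn carbopalladation at the unsubstituted styrene terminus and syn β-hydride elimination should give the E-stilbene, with the free phenol and the ester tolerated.

**Step 4**
Reactants: 5 methyl 3-{3-[(E)-2-[4-(benzyloxy)phenyl]ethenyl]-4-hydroxyphenyl}propanoate; 6 carbon monoxide; 7 methanol
Product: 8 methyl (2S,3S)-2-[4-(benzyloxy)phenyl]-5-(3-methoxy-3-oxopropyl)-2,3-dihydro-1-benzofuran-3-carboxylate
Conditions: Pd(OCOCF3)2 (10 mol %), the appropriate enantiomer of iPr-BOXAX [2,2'-bis(4-isopropyl-4,5-dihydrooxazol-2-yl)-1,1'-binaphthyl, with like axial and central configurations] (20 mol %), p-benzoquinone (3 equiv), CO (30 bar), MeOH–CH2Cl2, 0 °C to rt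
Reagents that add atoms: carbon monoxide, [C-]#[O+] (compound 6); methanol, CO (compound 7)
Why: Proposed new method: the divalent palladium–bis(oxazoline) complex binds the stilbene double bond, the ortho phenol oxygen attacks the carbon bearing the 4-benzyloxyphenyl group on the face away from the metal (anti oxypalladation), the resulting C3–palladium bond inserts CO with retention, methanol cleaves the acylpalladium to the ester and zerovalent palladium, and p-benzoquinone returns the metal to the divalent state. The closest known reactions are the enantioselective Wacker-type oxypalladation–alkoxycarbonylation dominoes of alkenyl phenols (exo closures that leave no β-hydrogen) and the cyclisation of 2-hydroxystilbenes to 2-arylbenzofurans by divalent palladium, whereas trapping of the 5-endo alkylpalladium by CO has not been shown. The dihydrofuran ring closes by O1–C2 bond formation in the 5-endo-trig mode, the only one open to the ortho hydroxyl because attack at the other alkene carbon would make a four-membered ring. C2 is controlled by the chiral ligand, which decides the alkene face that carries palladium and hence the face the oxygen attacks, and C3 is controlled by the E geometry through anti addition and stereoretentive insertion, which places aryl and ester trans. The step needs CO insertion to beat β-hydride elimination of the C2–H that lies syn to palladium (the path to the benzofuran), which is served by the benzylic nature of C3 (η3 coordination to the benzo ring fills the vacant site), the chelating ligand and CO under pressure, while the electron-rich aryl group on C2 directs the oxygen to that carbon.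

**Step 5**
Reactants: 8 methyl (2S,3S)-2-[4-(benzyloxy)phenyl]-5-(3-methoxy-3-oxopropyl)-2,3-dihydro-1-benzofuran-3-carboxylate
Product: 9 (2S,3S)-2-[4-(benzyloxy)phenyl]-N-methoxy-5-{3-[methoxy(methyl)amino]-3-oxopropyl}-N-methyl-2,3-dihydro-1-benzofuran-3-carboxamide
Conditions: MeNH(OMe)·HCl, AlMe3, CH2Cl2, 0 to 40 °C; then cold 1 M HCl
Reagents that add atoms: N,O-dimethylhydroxylamine hydrochloride, CNOC.Cl
Why: Weinreb aminolysis of esters by the aluminium amide should convert both esters under non-basic conditions, so that C2 is untouched and C3 can at most settle in the favoured trans arrangement.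

**Step 6**
Reactants: 10 4-bromoresorcinol (4-bromobenzene-1,3-diol)
Product: 11 2,4-bis(benzyloxy)-1-bromobenzene
Conditions: BnBr, K2CO3, DMF, 60 °C
Reagents that add atoms: benzyl bromide, BrCc1ccccc1
Why: Williamson ether synthesis should benzylate both phenols cleanly.

**Step 7**
Reactants: 11 2,4-bis(benzyloxy)-1-bromobenzene; 9 (2S,3S)-2-[4-(benzyloxy)phenyl]-N-methoxy-5-{3-[methoxy(methyl)amino]-3-oxopropyl}-N-methyl-2,3-dihydro-1-benzofuran-3-carboxamide
Product: 13 1-[2,4-bis(benzyloxy)phenyl]-3-[(2S,3S)-3-[2,4-bis(benzyloxy)benzoyl]-2-[4-(benzyloxy)phenyl]-2,3-dihydro-1-benzofuran-5-yl]propan-1-one, via 2,4-bis(benzyloxy)phenyllithium 12 (not isolated)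
Conditions: 11 (3.2 equiv), n-BuLi (3.0 equiv), THF, −78 °C; then 9, −78 to −40 °C; aq. NH4Cl
Reagents that add atoms: none
Why: Bromine–lithium exchange followed by the Weinreb ketone synthesis should give both ketones without over-addition, because each amide holds one aryllithium as a chelated tetrahedral adduct until work-up and, at −78 °C, addition should outpace removal of the hindered C3–H, whose reprotonation would in any case return the trans isomer.

**Step 8**
Reactants: 13 1-[2,4-bis(benzyloxy)phenyl]-3-[(2S,3S)-3-[2,4-bis(benzyloxy)benzoyl]-2-[4-(benzyloxy)phenyl]-2,3-dihydro-1-benzofuran-5-yl]propan-1-one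
Product: 14 1-(2,4-dihydroxyphenyl)-3-[(2S,3S)-3-(2,4-dihydroxybenzoyl)-2-(4-hydroxyphenyl)-2,3-dihydro-1-benzofuran-5-yl]propan-1-one
Conditions: H2 (1 atm), 10% Pd/C, EtOAc–MeOH, rt
Reagents that add atoms: none
Why: Catalytic hydrogenolysis should remove the five primary benzyl aryl ethers, while the hindered secondary O1–C2 ether of the ring and the hydrogen-bonded 2,4-dihydroxyaryl ketones are expected to react far more slowly at 1 atm and rt, and no stereocentre is touched.

**Compound list**

1 | methyl 3-(4-hydroxyphenyl)propanoate | COC(=O)CCc1ccc(O)cc1 | starting material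
2 | methyl 3-(4-hydroxy-3-iodophenyl)propanoate | COC(=O)CCc1ccc(O)c(I)c1 | intermediate
3 | 4-(benzyloxy)benzaldehyde | O=Cc1ccc(OCc2ccccc2)cc1 | starting material
4 | 1-(benzyloxy)-4-ethenylbenzene | C=Cc1ccc(OCc2ccccc2)cc1 | intermediate
5 | methyl 3-{3-[(E)-2-[4-(benzyloxy)phenyl]ethenyl]-4-hydroxyphenyl}propanoate | COC(=O)CCc1ccc(O)c(/C=C/c2ccc(OCc3ccccc3)cc2)c1 | intermediate
6 | carbon monoxide | [C-]#[O+] | starting material
7 | methanol | CO | starting material
8 | methyl (2S,3S)-2-[4-(benzyloxy)phenyl]-5-(3-methoxy-3-oxopropyl)-2,3-dihydro-1-benzofuran-3-carboxylate | COC(=O)CCc1ccc2c(c1)[C@H](C(=O)OC)[C@@H](c1ccc(OCc3ccccc3)cc1)O2 | intermediate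
9 | (2S,3S)-2-[4-(benzyloxy)phenyl]-N-methoxy-5-{3-[methoxy(methyl)amino]-3-oxopropyl}-N-methyl-2,3-dihydro-1-benzofuran-3-carboxamide | CON(C)C(=O)CCc1ccc2c(c1)[C@H](C(=O)N(C)OC)[C@@H](c1ccc(OCc3ccccc3)cc1)O2 | intermediate
10 | 4-bromoresorcinol (4-bromobenzene-1,3-diol) | Oc1ccc(Br)c(O)c1 | starting material
11 | 2,4-bis(benzyloxy)-1-bromobenzene | Brc1ccc(OCc2ccccc2)cc1OCc1ccccc1 | intermediate
12 | [2,4-bis(benzyloxy)phenyl]lithium | [Li]c1ccc(OCc2ccccc2)cc1OCc1ccccc1 | intermediate
13 | 1-[2,4-bis(benzyloxy)phenyl]-3-[(2S,3S)-3-[2,4-bis(benzyloxy)benzoyl]-2-[4-(benzyloxy)phenyl]-2,3-dihydro-1-benzofuran-5-yl]propan-1-one | O=C(CCc1ccc2c(c1)[C@H](C(=O)c3ccc(OCc4ccccc4)cc3OCc3ccccc3)[C@@H](c3ccc(OCc4ccccc4)cc3)O2)c1ccc(OCc2ccccc2)cc1OCc1ccccc1 | intermediate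
14 | 1-(2,4-dihydroxyphenyl)-3-[(2S,3S)-3-(2,4-dihydroxybenzoyl)-2-(4-hydroxyphenyl)-2,3-dihydro-1-benzofuran-5-yl]propan-1-one | O=C(CCc1ccc2c(c1)[C@H](C(=O)c1ccc(O)cc1O)[C@@H](c1ccc(O)cc1)O2)c1ccc(O)cc1O | target

**Step count**

Total steps: 8. Longest linear sequence: 6 steps (steps 1, 3, 4, 5, 7 and 8, from compound 1 to compound 14).

**Steps most likely to fail**

1. Step 4. β-Hydride elimination from the C3–palladium intermediate may outrun CO insertion, so that the alkene is consumed by aromatisation, or the ligand may discriminate the two alkene faces poorly. The fallback builds the same ring by the known enantioselective intramolecular C–H insertion of an aryldiazoacetate. It sets out from compound 2 and comes back at compound 8.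
 - O-Alkylation of 2 with purchased 4-(benzyloxy)benzyl chloride (K2CO3, DMF) should give methyl 3-[4-{[4-(benzyloxy)phenyl]methoxy}-3-iodophenyl]propanoate F1.
 - Palladium-catalysed α-arylation of 1-methoxy-1-(trimethylsilyloxy)ethene (Pd(dba)2, P(tBu)3, ZnF2, DMF, 80 °C) should give methyl 3-[4-{[4-(benzyloxy)phenyl]methoxy}-3-(2-methoxy-2-oxoethyl)phenyl]propanoate F2.
 - Diazo transfer with 4-acetamidobenzenesulfonyl azide and DBU in MeCN, which touches only the arylacetate CH2, should give methyl 3-[4-{[4-(benzyloxy)phenyl]methoxy}-3-(1-diazo-2-methoxy-2-oxoethyl)phenyl]propanoate F3.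
 - Rh2(R-PTTL)4, dirhodium tetrakis[N-phthaloyl-(R)-tert-leucinate] (or its mirror image, whichever sets C2 as S), in toluene at low temperature should insert the carbenoid into the ether CH2 and give the cis ester methyl (2S,3R)-2-[4-(benzyloxy)phenyl]-5-(3-methoxy-3-oxopropyl)-2,3-dihydro-1-benzofuran-3-carboxylate F4.
 - NaOMe in MeOH should then epimerise C3 to the trans diester 8.

2. Step 7. The aryllithium may deprotonate C3 instead of adding to the hindered C3 amide; that amide would then stay unreacted, and β-elimination of the ring phenoxide (ring opening with loss of the C2 configuration) could follow. The fallback goes through aldehydes, which add aryllithiums much faster than they enolise. It sets out from compound 8 and comes back at compound 13.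
 - LiAlH4 (THF, 0 °C) should give 3-[(2S,3R)-2-[4-(benzyloxy)phenyl]-3-(hydroxymethyl)-2,3-dihydro-1-benzofuran-5-yl]propan-1-ol F5.
 - Dess–Martin periodinane (NaHCO3, CH2Cl2) should give (2S,3S)-2-[4-(benzyloxy)phenyl]-5-(3-oxopropyl)-2,3-dihydro-1-benzofuran-3-carbaldehyde F6, to be used at once.
 - Addition of aryllithium 12 (THF, −78 °C) should give 1-[2,4-bis(benzyloxy)phenyl]-3-[(2S,3R)-3-{[2,4-bis(benzyloxy)phenyl](hydroxy)methyl}-2-[4-(benzyloxy)phenyl]-2,3-dihydro-1-benzofuran-5-yl]propan-1-ol F7, a mixture of epimers at the two carbinol carbons.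
 - A second Dess–Martin oxidation should give diketone 13.

3. Step 8. Over-reduction may set in during the long exposure needed to remove five benzyl ethers: hydrogenolytic opening of the O1–C2 benzylic bond once the 4-hydroxyphenyl group is free, or reduction of the aryl ketones. The fallback changes the protecting-group plan so that the end-game is acid-mediated. It sets out from compound 9 and comes back at compound 14.
 - A short hydrogenolysis (H2, Pd/C, EtOAc) of the single benzyl ether of 9, at a stage that holds no ketone, should give (2S,3S)-2-(4-hydroxyphenyl)-N-methoxy-5-{3-[methoxy(methyl)amino]-3-oxopropyl}-N-methyl-2,3-dihydro-1-benzofuran-3-carboxamide F8.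
 - MOMCl and iPr2NEt in CH2Cl2 should give (2S,3S)-N-methoxy-5-{3-[methoxy(methyl)amino]-3-oxopropyl}-2-[4-(methoxymethoxy)phenyl]-N-methyl-2,3-dihydro-1-benzofuran-3-carboxamide F9.
 - 4-Bromoresorcinol 10 with MOMCl and iPr2NEt should give 1-bromo-2,4-bis(methoxymethoxy)benzene F10, and n-BuLi (THF, −78 °C) should turn it into [2,4-bis(methoxymethoxy)phenyl]lithium F11.
 - Addition of F11 to F9 should give 1-[2,4-bis(methoxymethoxy)phenyl]-3-[(2S,3S)-3-[2,4-bis(methoxymethoxy)benzoyl]-2-[4-(methoxymethoxy)phenyl]-2,3-dihydro-1-benzofuran-5-yl]propan-1-one F12.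
 - HCl in MeOH–THF (rt to 40 °C) should remove the five methoxymethyl groups and give target 14.

**Further compounds**

F1 | step 4 | methyl 3-[4-{[4-(benzyloxy)phenyl]methoxy}-3-iodophenyl]propanoate | COC(=O)CCc1ccc(OCc2ccc(OCc3ccccc3)cc2)c(I)c1
F2 | step 4 | methyl 3-[4-{[4-(benzyloxy)phenyl]methoxy}-3-(2-methoxy-2-oxoethyl)phenyl]propanoate | COC(=O)CCc1ccc(OCc2ccc(OCc3ccccc3)cc2)c(CC(=O)OC)c1
F3 | step 4 | methyl 3-[4-{[4-(benzyloxy)phenyl]methoxy}-3-(1-diazo-2-methoxy-2-oxoethyl)phenyl]propanoate | COC(=O)CCc1ccc(OCc2ccc(OCc3ccccc3)cc2)c(C(=[N+]=[N-])C(=O)OC)c1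
F4 | step 4 | methyl (2S,3R)-2-[4-(benzyloxy)phenyl]-5-(3-methoxy-3-oxopropyl)-2,3-dihydro-1-benzofuran-3-carboxylate | COC(=O)CCc1ccc2c(c1)[C@@H](C(=O)OC)[C@@H](c1ccc(OCc3ccccc3)cc1)O2
F5 | step 7 | 3-[(2S,3R)-2-[4-(benzyloxy)phenyl]-3-(hydroxymethyl)-2,3-dihydro-1-benzofuran-5-yl]propan-1-ol | OCCCc1ccc2c(c1)[C@H](CO)[C@@H](c1ccc(OCc3ccccc3)cc1)O2
F6 | step 7 | (2S,3S)-2-[4-(benzyloxy)phenyl]-5-(3-oxopropyl)-2,3-dihydro-1-benzofuran-3-carbaldehyde | O=CCCc1ccc2c(c1)[C@H](C=O)[C@@H](c1ccc(OCc3ccccc3)cc1)O2
F7 | step 7 | 1-[2,4-bis(benzyloxy)phenyl]-3-[(2,3-trans, ring configuration as in 13)-3-{[2,4-bis(benzyloxy)phenyl](hydroxy)methyl}-2-[4-(benzyloxy)phenyl]-2,3-dihydro-1-benzofuran-5-yl]propan-1-ol, mixture of carbinol epimers | OC(CCc1ccc2c(c1)[C@H](C(O)c3ccc(OCc4ccccc4)cc3OCc3ccccc3)[C@@H](c3ccc(OCc4ccccc4)cc3)O2)c1ccc(OCc2ccccc2)cc1OCc1ccccc1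
F8 | step 8 | (2S,3S)-2-(4-hydroxyphenyl)-N-methoxy-5-{3-[methoxy(methyl)amino]-3-oxopropyl}-N-methyl-2,3-dihydro-1-benzofuran-3-carboxamide | CON(C)C(=O)CCc1ccc2c(c1)[C@H](C(=O)N(C)OC)[C@@H](c1ccc(O)cc1)O2
F9 | step 8 | (2S,3S)-N-methoxy-5-{3-[methoxy(methyl)amino]-3-oxopropyl}-2-[4-(methoxymethoxy)phenyl]-N-methyl-2,3-dihydro-1-benzofuran-3-carboxamide | CON(C)C(=O)CCc1ccc2c(c1)[C@H](C(=O)N(C)OC)[C@@H](c1ccc(OCOC)cc1)O2
F10 | step 8 | 1-bromo-2,4-bis(methoxymethoxy)benzene | COCOc1ccc(Br)c(OCOC)c1
F11 | step 8 | [2,4-bis(methoxymethoxy)phenyl]lithium | [Li]c1ccc(OCOC)cc1OCOC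
F12 | step 8 | 1-[2,4-bis(methoxymethoxy)phenyl]-3-[(2S,3S)-3-[2,4-bis(methoxymethoxy)benzoyl]-2-[4-(methoxymethoxy)phenyl]-2,3-dihydro-1-benzofuran-5-yl]propan-1-one | O=C(CCc1ccc2c(c1)[C@H](C(=O)c3ccc(OCOC)cc3OCOC)[C@@H](c3ccc(OCOC)cc3)O2)c1ccc(OCOC)cc1OCOC
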